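The data come from a simulation from invented constants; scatter was added.

A one-step world puts every lost substrate into target, but in the east run, the flask asked about, 58.0% of the substrate is gone by 15.0 min while target reads 22%.

| flask | substrate | coupling partner | free catalyst | temperature | remark | time |
|---|---|---|---|---|---|---|
| east | 0.21 M | 0.189 M | 1 mM | 20 °C | the very flask that is asked about, followed so far |  |
| north | 0.21 M | 0.189 M | 1 mM | 5 °C | run made earlier |  |
| flask | 0.21 M | 0.189 M | 1.0 mM | 20 °C |  | 25 min |

| run | time / min | target / % | substrate / % |
|---|---|---|---|
| east | 1.00 | 7 | 92 |
| east | 3.00 | 15 | 84 |
| east | 5.00 | 18 | 71 |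
| east | 8.00 | 20 | 64 |
| east | 12.0 | 24 | 48 |
| east | 15.0 | 22 | 42 |
| north | 2.00 | 9 | 93 |
| north | 6.00 | 14 | 81 |
| north | 10.0 | 21 | 76 |
| north | 15.0 | 27 | 62 |
| north | 25.0 | 35 | 45 |
| north | 30.0 | 37 | 38 |

(readings scatter by 1.5 percentage points)

- grey: at 25 min add coupling partner, 100% of the amount charged, then wait 12 min
- red: at 25 min raise the temperature by 20 K, then wait 12 min
- green: at 25 min take out 90% of the target then present, then wait 12 min
- violet: at 25 min add free catalyst, 50.0% of the amount charged, then wait 12 min
- teal: change nothing and wait 12 min more

- target that was removed still counts
- the earlier runs were read with a standard deviation of 1.5 percentage points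
- additions bring no volume worth counting

- target, in percent of the substrate first charged, at 25 min
- which option adds most target ("none" when 2 percentage points or less is all one gets) (grey / red / green / violet / teal / none)
- target present, with what was taken out counted in, in percent of the substrate first charged, after violet
- target present, with what was taken out counted in, in percent of the substrate first charged, after teal

Your working assumption is that each substrate lost beyond target took one target with it, so for the east run:

made = (substrate lost + target) / 2

This gives 23.5% by 5.00 min and 40.0% by 15.0 min, each carrying 1.1 percentage points of scatter.

Which numbers must you know well? The north run stands at another temperature, so you leave it out. The catalyst charge never varies, so the readings are silent on violet. The making rate, 0.0470 /min of the charge in the first window and 0.0165 /min in the second, needs only rough knowledge: read its fall a quarter slower, and coupling partner left at 25 min is 7.30%. The share of partner reaching target passes straight into grey's figure, so that one matters.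

Mean substrate fell from 85.5% to 56.5%, a factor of 1.51, and the making rate fell faster than that, by 2.85. So you take the rate as first order in coupling partner, the limiting reagent, and call its pseudo-first-order constant the partner clock:

clock = ln(first rate / second rate) / time between window centres = 0.140 /min

share of partner reaching target = 50.7%

In this flask, partner left at 25 min is then 3.05%, worth 1.4 points of new target to teal, green, violet or red. Grey's fresh charge offers 37 points of target made, before any loss of target, so you choose grey.

The forecast gives 16% now, 8% after violet and 8.6% after teal, and calls green “clearly the best”.

The flask gives 17.2% at 25 min, and grey adds 15 points, with 13.0% after violet and 12.7% after teal. Coupling partner stands at 3.38% of its charge at 25.0 min, where the clock said 3.05%.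

    catalyst intermediate B → free catalyst + target (k = 84.0 /min, Ea = 69.0 kJ/mol)
    coupling partner + catalyst intermediate A ⇌ catalyst intermediate B (K = 1.80 /M, k = 580 /M/min, Ea = 51.0 kJ/mol, ΔH = −31.0 kJ/mol)
    substrate + free catalyst ⇌ catalyst intermediate A (K = 12.0 /M, k = 3500 /M/min, Ea = 49.0 kJ/mol, ΔH = −76.0 kJ/mol)
    coupling partner → decomposed reagent (k = 0.0720 /min, Ea = 92.0 kJ/mol)
    substrate + target → side product (k = 0.510 /M/min, Ea = 58.0 kJ/mol)
    (constants at 20 °C)

For the neighbouring flask with 0.32 M of coupling partner, clock and share give 74.7% made, while its end, 36.9% target with 11% substrate left, gives 62.9% by the same sum.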